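**Plan**

- Numbering (daucane): C1 = ring-fusion carbon with CH3; C2, C3 = CH2; C4 = carbinol carbon with isopropyl; C5 = ring-fusion CH; C6 = benzoyloxy carbon; C7 = CH2; C8(CH3)=C9; C10 = angeloyloxy carbon, bonded to C1. β is the face of the C1 methyl.
- Cuts, in retrosynthetic order: the two ester C–O bonds (C10, C6); C4–isopropyl (back to a C4 ketone); C8–CH3 (back to C8–CO2Et); C6–O and C5–H (back to a C5=C6 alkene); last, C7–C8 and C10–C1 of the seven-membered ring.
- Enabling feature: in the seven-membered ring the allyl unit C8=C9–C10 is joined at both ends to the four-carbon unit C7–C6–C5–C1, whose C5–C1 bond is the fusion bond to the cyclopentane. The ring is therefore a masked cyclohepta-1,4-diene (C8=C9, C5=C6), the adduct of a 2-methyl-1-vinylcyclopentene (diene C7=C6–C5=C1) and a vinylcarbene (C8–C9=C10).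
- Forward order: the five-membered ring is carried in the diene; a cyclopropane forms on the vinyl group and a Cope rearrangement closes the seven-membered ring; then C5/C6, the C8 methyl, the benzoate, the C4 carbinol and the angelate.
- Stereochemistry: C1 and C10 come from a chiral dirhodium catalyst, relayed through the cyclopropane and the boat Cope; C5 and C6 from cis delivery of H and Si by a tether on the C10 oxygen; C4 from addition anti to C6 and the C1 methyl.

Key step: step 5

Remarks on the chemistry: 1, 4 and 5 are taken as catalogue chemicals. Rh2(S-DOSP)4 is dirhodium tetrakis[(S)-N-(4-dodecylbenzenesulfonyl)prolinate]; its sense of induction is assumed to follow that known for cyclopropanation of styrene with donor/acceptor diazoacetates. Diazo compounds 6 and 7 are kept cold and used promptly.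

**Step 1**
Reactants: 1 2-bromo-3-methylcyclopent-2-en-1-one
Product: 2 6-bromo-7-methyl-1,4-dioxaspiro[4.4]non-6-ene
Conditions: ethylene glycol, p-TsOH·H2O (cat.), benzene, reflux, Dean–Stark trap
Reagents that add atoms: ethylene glycol, OCCO
Why: Acid-catalysed ketalisation masks the future C4 carbonyl; the bromine on the alkene keeps the double bond in place.

**Step 2**
Reactants: 2 6-bromo-7-methyl-1,4-dioxaspiro[4.4]non-6-ene
Product: 3 6-ethenyl-7-methyl-1,4-dioxaspiro[4.4]non-6-ene
Conditions: tributyl(vinyl)stannane, Pd(PPh3)4 (5 mol%), toluene, 100 °C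
Reagents that add atoms: tributyl(vinyl)stannane, C=C[Sn](CCCC)(CCCC)CCCC
Why: Stille coupling of the alkenyl bromide should give the diene C7=C6–C5=C1; no stereocentre is formed.

**Step 3**
Reactants: 4 (tert-butyldimethylsilyloxy)acetaldehyde; 5 ethyl diazoacetate
Product: 6 ethyl 4-(tert-butyldimethylsilyloxy)-2-diazo-3-hydroxybutanoate (racemic)
Conditions: DBU (10 mol%), MeCN, rt
Reagents that add atoms: none
Why: Base-catalysed aldol-type addition of the diazoacetate C–H to the aldehyde; the carbinol centre is racemic and is removed in step 4.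

**Step 4**
Reactants: 6 ethyl 4-(tert-butyldimethylsilyloxy)-2-diazo-3-hydroxybutanoate
Product: 7 ethyl (E)-4-(tert-butyldimethylsilyloxy)-2-diazobut-3-enoate
Conditions: POCl3, Et3N, CH2Cl2, 0 °C
Reagents that add atoms: none
Why: Dehydration of the β-hydroxy diazo ester through its dichlorophosphate should give the conjugated (E)-enol silyl ether, which fixes the later C10 configuration.

**Step 5**
Reactants: 3 6-ethenyl-7-methyl-1,4-dioxaspiro[4.4]non-6-ene; 7 ethyl (E)-4-(tert-butyldimethylsilyloxy)-2-diazobut-3-enoate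
Product: 9 ethyl 10α-(tert-butyldimethylsilyloxy)-4,4-ethylenedioxy-1β-methylbicyclo[5.3.0]deca-5,8-diene-8-carboxylate (daucane numbering), via cis-divinylcyclopropane 8 (not isolated)
Conditions: Rh2(S-DOSP)4 (1 mol%), 7 (1.3 equiv) added over 2 h to 3 in degassed hexanes, −40 °C → rt; then toluene, 80 °C
Reagents that add atoms: none
Why: The dirhodium tetracarboxylate turns 7 into a donor/acceptor vinylcarbenoid that adds to the terminal vinyl group of 3 (C6=C7) in a [2+1] closure, giving cyclopropane 8 with the siloxyvinyl and cyclopentenyl groups cis (C7–C8 bond formed). 8 then undergoes a divinylcyclopropane Cope rearrangement through the boat transition state: C6–C8 breaks and C10–C1 closes the seven-membered ring by [3,3] shift, a formal [4+3] whose closest known type is the tandem cyclopropanation/Cope reaction of vinyldiazoacetates with dienes. The two cyclopropane stereocentres (1R,2S) are set by the chiral catalyst and are exchanged stereospecifically for C1 and C10. Because the C1 methyl is the Z substituent of the ring alkene and the siloxy group the E substituent of the enol ether, the boat places OTBS (α) trans to CH3 (β). The step needs attack at the carbenoid carbon and not at the oxygen-bearing vinylogous carbon (favoured by the E substituent, the hydrocarbon solvent and the electron-rich carboxylate ligands), reaction at the vinyl group and not at the tetrasubstituted C5=C1 bond (sterics), and cis-divinyl geometry (the usual preference of donor/acceptor carbenoids).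

**Step 6**
Reactants: 9 ethyl 10α-(tert-butyldimethylsilyloxy)-4,4-ethylenedioxy-1β-methylbicyclo[5.3.0]deca-5,8-diene-8-carboxylate
Product: 10 ethyl 4,4-ethylenedioxy-10α-hydroxy-1β-methylbicyclo[5.3.0]deca-5,8-diene-8-carboxylate
Conditions: tetrabutylammonium fluoride, THF, 0 °C → rt
Reagents that add atoms: none
Why: Fluoride cleavage of the silyl ether frees the α-hydroxyl at C10; the γ-hydroxy enoate cannot lactonise because CO2Et and C10 are trans on C8=C9.

**Step 7**
Reactants: 10 ethyl 4,4-ethylenedioxy-10α-hydroxy-1β-methylbicyclo[5.3.0]deca-5,8-diene-8-carboxylate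
Product: 13 ethyl 4,4-ethylenedioxy-6α,10α-dihydroxy-1β-methyl-5αH-bicyclo[5.3.0]dec-8-ene-8-carboxylate, via hydrosilyl ether 11 (not isolated), via cyclic siloxane 12 (not isolated)
Conditions: (HMe2Si)2NH, neat, rt, then vacuum; Pt2[(CH2=CHSiMe2)2O]3 (0.5 mol% Pt), toluene, 60 °C; then 30% H2O2, KF, KHCO3, THF/MeOH, rt → 40 °C
Reagents that add atoms: hydrogen peroxide, OO (the C6 oxygen); 1,1,3,3-tetramethyldisilazane, C[SiH](C)N[SiH](C)C (silicon present only in 11 and 12)
Why: Silicon-tethered intramolecular hydrosilylation followed by Tamao oxidation: the Si–H held on the α-oxygen at C10 should add cis across C5=C6 from the concave α face that external reagents would avoid, with Si going to C6 (six-membered oxasilinane; the five-membered alternative needs a Si–C bond at the fully substituted C5, and the enoate alkene is electron-poor), and oxidation with retention then gives 5α-H and 6α-OH.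

**Step 8**
Reactants: 13 ethyl 4,4-ethylenedioxy-6α,10α-dihydroxy-1β-methyl-5αH-bicyclo[5.3.0]dec-8-ene-8-carboxylate
Product: 14 4,4-ethylenedioxy-8-(hydroxymethyl)-1β-methyl-5αH-bicyclo[5.3.0]dec-8-ene-6α,10α-diol
Conditions: i-Bu2AlH (5 equiv), CH2Cl2, −78 → 0 °C; aq. potassium sodium tartrate (KNaC4H4O6)
Reagents that add atoms: none
Why: 1,2-Reduction of the α,β-unsaturated ester to the primary allylic alcohol; ketal and stereocentres are untouched.

**Step 9**
Reactants: 14 4,4-ethylenedioxy-8-(hydroxymethyl)-1β-methyl-5αH-bicyclo[5.3.0]dec-8-ene-6α,10α-diol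
Product: 16 4,4-ethylenedioxy-1β,8-dimethyl-5αH-bicyclo[5.3.0]dec-8-ene-6α,10α-diol, via allylic chloride 15 (not isolated)
Conditions: N-chlorosuccinimide, Me2S, CH2Cl2, −20 → 0 °C; then LiEt3BH (excess), THF, 0 °C → rt
Reagents that add atoms: none
Why: Corey–Kim chlorination should pick the unhindered primary allylic hydroxyl over the two secondary ones, and SN2 displacement by hydride then gives the C8 methyl without moving the C8=C9 bond.

**Step 10**
Reactants: 16 4,4-ethylenedioxy-1β,8-dimethyl-5αH-bicyclo[5.3.0]dec-8-ene-6α,10α-diol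
Product: 17 4,4-ethylenedioxy-10α-hydroxy-1β,8-dimethyl-5αH-bicyclo[5.3.0]dec-8-en-6α-yl benzoate
Conditions: benzoyl chloride (1.1 equiv), pyridine, DMAP (cat.), CH2Cl2, −20 → 0 °C
Reagents that add atoms: benzoyl chloride, O=C(Cl)c1ccccc1
Why: Acylation should occur at the C6 hydroxyl in preference to the C10 hydroxyl, which is neopentylic (next to quaternary C1) and allylic.

**Step 11**
Reactants: 17 4,4-ethylenedioxy-10α-hydroxy-1β,8-dimethyl-5αH-bicyclo[5.3.0]dec-8-en-6α-yl benzoate
Product: 18 10α-hydroxy-1β,8-dimethyl-4-oxo-5αH-bicyclo[5.3.0]dec-8-en-6α-yl benzoate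
Conditions: PPTS, acetone/H2O, 50 °C
Reagents that add atoms: water, O
Why: Mild acid hydrolysis of the ketal frees the C4 ketone without enolising C5 or ionising the allylic C10 alcohol.

**Step 12**
Reactants: 18 10α-hydroxy-1β,8-dimethyl-4-oxo-5αH-bicyclo[5.3.0]dec-8-en-6α-yl benzoate
Product: 19 4β,10α-dihydroxy-5αH-dauc-8-en-6α-yl benzoate
Conditions: i-PrMgCl, CeCl3 (dried), THF, −78 °C; aq. NH4Cl
Reagents that add atoms: isopropylmagnesium chloride, CC(C)[Mg]Cl
Why: Organocerium 1,2-addition (low basicity limits enolisation, loss of benzoate and reduction); the nucleophile should enter the cyclopentanone on the α face, anti to the adjacent C5–C6 bond and to the 1,3-related C1 methyl, giving 4β-OH and 4α-isopropyl.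

**Step 13**
Reactants: 19 4β,10α-dihydroxy-5αH-dauc-8-en-6α-yl benzoate
Product: 20 10α-[(Z)-2-methylbut-2-enoyloxy]-4β-hydroxy-5αH-dauc-8-en-6α-yl benzoate (target)
Conditions: angelic acid, 2,4,6-trichlorobenzoyl chloride, Et3N, toluene, rt; then 19, 80 °C
Reagents that add atoms: angelic acid, C/C=C(/C)C(=O)O
Why: Mixed-anhydride (Yamaguchi-type) esterification without a nucleophilic catalyst should acylate the secondary C10 hydroxyl without Z-to-E isomerisation; the tertiary C4 hydroxyl does not react.

**Compound list**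

1 | 2-bromo-3-methylcyclopent-2-en-1-one | CC1=C(Br)C(=O)CC1 | starting material
2 | 6-bromo-7-methyl-1,4-dioxaspiro[4.4]non-6-ene | CC1=C(Br)C2(CC1)OCCO2 | intermediate
3 | 6-ethenyl-7-methyl-1,4-dioxaspiro[4.4]non-6-ene | C=CC1=C(C)CCC12OCCO2 | intermediate
4 | (tert-butyldimethylsilyloxy)acetaldehyde | O=CCO[Si](C)(C)C(C)(C)C | starting material
5 | ethyl diazoacetate | CCOC(=O)C=[N+]=[N-] | starting material
6 | ethyl 4-(tert-butyldimethylsilyloxy)-2-diazo-3-hydroxybutanoate (racemic) | CCOC(=O)C(=[N+]=[N-])C(O)CO[Si](C)(C)C(C)(C)C | intermediate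
7 | ethyl (E)-4-(tert-butyldimethylsilyloxy)-2-diazobut-3-enoate | CCOC(=O)C(=[N+]=[N-])/C=C/O[Si](C)(C)C(C)(C)C | intermediate
8 | ethyl (1R,2S)-1-[(E)-2-(tert-butyldimethylsilyloxy)ethenyl]-2-(7-methyl-1,4-dioxaspiro[4.4]non-6-en-6-yl)cyclopropane-1-carboxylate | CCOC(=O)[C@]1(/C=C/O[Si](C)(C)C(C)(C)C)C[C@H]1C1=C(C)CCC12OCCO2 | intermediate
9 | ethyl 10α-(tert-butyldimethylsilyloxy)-4,4-ethylenedioxy-1β-methylbicyclo[5.3.0]deca-5,8-diene-8-carboxylate | CC(C)(C)[Si](C)(C)O[C@@H]1C=C(C(=O)OCC)CC=C2[C@]1(C)CCC23OCCO3 | intermediate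
10 | ethyl 4,4-ethylenedioxy-10α-hydroxy-1β-methylbicyclo[5.3.0]deca-5,8-diene-8-carboxylate | O[C@@H]1C=C(C(=O)OCC)CC=C2[C@]1(C)CCC23OCCO3 | intermediate
11 | 10α-O-(dimethylsilyl) ether of 10 (Si–H) | C[SiH](C)O[C@@H]1C=C(C(=O)OCC)CC=C2[C@]1(C)CCC23OCCO3 | intermediate
12 | cyclic siloxane, SiMe2 bridging O10 and C6 on the α face, 5α-H | C[Si]4(C)O[C@@H]1C=C(C(=O)OCC)C[C@H]4[C@@H]2[C@]1(C)CCC23OCCO3 | intermediate
13 | ethyl 4,4-ethylenedioxy-6α,10α-dihydroxy-1β-methyl-5αH-bicyclo[5.3.0]dec-8-ene-8-carboxylate | O[C@@H]1C=C(C(=O)OCC)C[C@H](O)[C@@H]2[C@]1(C)CCC23OCCO3 | intermediate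
14 | 4,4-ethylenedioxy-8-(hydroxymethyl)-1β-methyl-5αH-bicyclo[5.3.0]dec-8-ene-6α,10α-diol | O[C@@H]1C=C(CO)C[C@H](O)[C@@H]2[C@]1(C)CCC23OCCO3 | intermediate
15 | 8-(chloromethyl)-4,4-ethylenedioxy-1β-methyl-5αH-bicyclo[5.3.0]dec-8-ene-6α,10α-diol | O[C@@H]1C=C(CCl)C[C@H](O)[C@@H]2[C@]1(C)CCC23OCCO3 | intermediate
16 | 4,4-ethylenedioxy-1β,8-dimethyl-5αH-bicyclo[5.3.0]dec-8-ene-6α,10α-diol | O[C@@H]1C=C(C)C[C@H](O)[C@@H]2[C@]1(C)CCC23OCCO3 | intermediate
17 | 4,4-ethylenedioxy-10α-hydroxy-1β,8-dimethyl-5αH-bicyclo[5.3.0]dec-8-en-6α-yl benzoate | O[C@@H]1C=C(C)C[C@H](OC(=O)c3ccccc3)[C@@H]2[C@]1(C)CCC24OCCO4 | intermediate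
18 | 10α-hydroxy-1β,8-dimethyl-4-oxo-5αH-bicyclo[5.3.0]dec-8-en-6α-yl benzoate | O[C@@H]1C=C(C)C[C@H](OC(=O)c3ccccc3)[C@@H]2[C@]1(C)CCC2=O | intermediate
19 | 4β,10α-dihydroxy-5αH-dauc-8-en-6α-yl benzoate | O[C@@H]1C=C(C)C[C@H](OC(=O)c3ccccc3)[C@@H]2[C@]1(C)CC[C@@]2(O)C(C)C | intermediate
20 | 10α-angeloyloxy-4β-hydroxy-5αH-dauc-8-en-6α-yl benzoate | C/C=C(/C)C(=O)O[C@@H]1C=C(C)C[C@H](OC(=O)c2ccccc2)[C@@H]2[C@]1(C)CC[C@@]2(O)C(C)C | target

**Step count and risks**

Total: 13 steps. Longest linear sequence: 11 steps (steps 1, 2, 5–13).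

Most likely to fail:

1. Step 5. The diene may attack the oxygen-bearing vinylogous carbon of the carbenoid, the enol ether of 7 may be cyclopropanated by its own carbenoid, the Cope may stall at the tetrasubstituted terminus, or enantiocontrol may erode. Fallback from 3 to 10: the same catalyst with the parent ethyl 2-diazobut-3-enoate should give the C10-unsubstituted cycloheptadiene ester F1. γ-Deprotonation at C10 (LiN(i-Pr)2, THF/HMPA, −78 °C) and O-silylation (TBSCl) should give the silyl ketene acetal F2. Vinylogous Rubottom oxidation (dimethyldioxirane, acetone, −78 °C, then KF work-up) at the γ-carbon, expected on the face away from the C1 methyl, returns the route at 10.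

2. Step 7. The hydrosilane may be delivered to the wrong alkene (closure onto C8 or conjugate reduction of the enoate), or insertion at the crowded C5=C6 bond may not occur.

3. Step 12. The hindered ketone may enolise (with epimerisation at C5 or loss of benzoate), be reduced by β-hydride transfer, or be attacked with poor facial selectivity. Fallback from 18 to 19: the smaller sp2 nucleophile isopropenylmagnesium bromide with CeCl3 (THF, −78 °C) should give the isopropenyl carbinol F3. Hydrogenation of its 1,1-disubstituted alkene (H2, RhCl(PPh3)3, benzene, rt), which leaves the trisubstituted ring alkene alone, returns the route at 19.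

**Further compounds**

F1 | step 5 | ethyl 4,4-ethylenedioxy-1β-methylbicyclo[5.3.0]deca-5,8-diene-8-carboxylate | CCOC(=O)C1=CC[C@@]2(C)CCC3(OCCO3)C2=CC1
F2 | step 5 | tert-butyldimethylsilyl ketene acetal of F1 (dienol ether C10=C9–C8=C(OEt)OSi) | CCOC(O[Si](C)(C)C(C)(C)C)=C1C=C[C@@]2(C)CCC3(OCCO3)C2=CC1
F3 | step 12 | 4β,10α-dihydroxy-4α-isopropenyl-1β,8-dimethyl-5αH-bicyclo[5.3.0]dec-8-en-6α-yl benzoate | O[C@@H]1C=C(C)C[C@H](OC(=O)c3ccccc3)[C@@H]2[C@]1(C)CC[C@@]2(O)C(C)=C
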